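The earlier runs and the new flask were computed on assumed constants, noise included.

Picture a one-step world: the coupling partner adds once to the substrate, what the substrate loses stands in the two mono adducts, and double product stays at nil. One chemist holds this view of the flask below, and a second holds that either mono adduct takes a further coupling partner.

in all of them: substrate 46 mM
- south: coupling partner 46 mM (fed, over 8.0 h); run made earlier; the fed solution adds 0.10 times the starting volume
- west: coupling partner 100 mM (fed, over 8.0 h); run made earlier; the fed solution adds 0.10 times the starting volume
- flask: coupling partner 69.0 mM (fed, over 8.0 h); the fed solution adds 0.10 times the starting volume; time 8.0 h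

| run | time / h | substrate / % | single product / % | other mono adduct / % |
|---|---|---|---|---|
| south | 0.333 | 100.6 | 0 | 1.3 |
| south | 1.00 | 96.2 | 1.2 | 2.0 |
| south | 1.50 | 94.7 | 2.7 | 0.9 |
| south | 2.50 | 87.9 | 5.4 | 7.9 |
| south | 4.00 | 78.5 | 5.3 | 12.6 |
| south | 5.00 | 71.1 | 7.8 | 17.1 |
| west | 0.333 | 99.3 | 0 | 1.9 |
| west | 1.00 | 92.9 | 3.3 | 1.4 |
| west | 1.50 | 90.0 | 6.4 | 7.2 |
| west | 2.50 | 75.1 | 9.7 | 14.3 |
| west | 4.00 | 54.8 | 21.1 | 22.0 |
| west | 5.00 | 40.4 | 22.3 | 27.3 |

(each reading ± 1 percentage point)

- every charge counts on the volume at the start, and the solution that is fed holds the whole dose
- a reading or a percentage of single product counts all its forms, free or not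

1. substrate at 8.0 h, in percent of the substrate charged
2. single product at 8.0 h, in percent of the substrate charged
3. other mono adduct at 8.0 h, in percent of the substrate charged
4. double product at 8.0 h, in percent of the substrate charged

The one-step chemist points to the south run: at 5.00 h the gap, meaning the charge minus the 3 readings, is 4.00%, with a scatter of 1 percentage point in each reading. The flask would then hold 68.0% of mono adducts at the forecast's substrate, and no double product.

The second chemist answers with the west run, whose gap at 5.00 h is 10.0%, and goes to logarithms. Let a be the fraction of substrate left. If both additions run in proportion to c(coupling partner), then x = ln(1/a) counts the exposure to the partner, however the feed ran. For a slow second addition, double product is about s times g, where g is x minus the fraction of substrate lost and s is the rate constant of the second addition over that of the first, the selectivity factor. The south gap sits on a g of 0.0521, smaller than the west run's 0.310, so s is read from the west run, as a reading with its scatter: s = 0.322.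

The forecast, this chemist's side, says “Second addition runs at about a third of k” and gives substrate 32%, single product 20%, other mono adduct 31% and double product 17%. My own reckoning at that substrate has g = 0.459 and gives 14.8% of double product, lower than the forecast's figure.

The flask gives substrate 31.6%, single product 19.3%, other mono adduct 31.3% and double product 17.8%.

    substrate + coupling partner → other mono adduct (k = 5.79 M⁻¹ h⁻¹)
    crystals ⇌ single product, rate k2*(cs2 - [single product]) while solid is left; crystals form when [single product] > cs2 (solubility = 2.10 mM, k = 64.8 h⁻¹)
    coupling partner + other mono adduct → double product (k = 4.29 M⁻¹ h⁻¹)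
    substrate + coupling partner ⇌ single product (K = 7.70 M⁻¹, k = 8.46 M⁻¹ h⁻¹)
    coupling partner + single product → double product (k = 10.5 M⁻¹ h⁻¹)

The forecast holds, and s times g at this substrate gives 15.1%, which is 2.7 points short. The one-step view keeps the south run up to 2.50 h, where s times g is 0.257% and the gap reads −1.20%. The neighbouring flask takes 110 mM of substrate with the same coupling partner. Its substrate ends at 52.7%, so g is 0.168 and s times g gives 5.41%, and its double product stands at 4.72%.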